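All runs come from a simulation with constants of no real substance; scatter was added.

In the first 10 h, the elm run, charged with 0.300 M of free catalyst, reaches c(product) = 0.037 M, while the birch run, charged with 0.100 M, reaches 0.016 M; each reading has a scatter of 0.01 M.

| setting | birch | oak | elm | cedar |
|---|---|---|---|---|
| substrate | 1.00 M | 0.500 M | 1.00 M | 3.00 M |
| free catalyst | 0.100 M | 0.100 M | 0.300 M | 0.100 M |
| time |  |  |  | 250 h |

| birch run: time / h | birch run: [product] / M | oak run: time / h | oak run: [product] / M | elm run: time / h | elm run: [product] / M |
|---|---|---|---|---|---|
| 10 | 0.016 | 10 | 0 | 10 | 0.037 |
| 22 | 0.034 | 22 | 0.002 | 22 | 0.049 |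
| 50 | 0.099 | 50 | 0.035 | 50 | 0.103 |
| 110 | 0.201 | 110 | 0.101 | 110 | 0.207 |
| 250 | 0.387 | 250 | 0.188 | 250 | 0.404 |

(each reading ± 0.01 M)

- how the opening rate goes with [free catalyst] round the charge of the birch run: the exponent of the rate at two percent of substrate gone to product
- how the opening rate goes with [substrate] round the charge of the birch run: the exponent of the rate at two percent of substrate gone to product (one fixed amount of product, the same in the runs compared)
- product in the cedar run at 250 h, as a share of the substrate charged

- Overall: substrate -> product, with free catalyst as catalyst.
- Constant volume, constant temperature.
- Bound and free are read together.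
- An order is taken over about fifteen percent of the charge, up and down.

That early gap of 0.0210 M is the fastest rung: a catalysed extra, visible in the elm run. By the late stretch it hardly shows. From 110 h to 250 h, the elm run gains 0.197 M and the birch run 0.186 M, although elm holds more free catalyst. The oak run, with half the substrate of birch, gains 0.0870 M, about half of the birch gain.

So the slowest rung follows substrate. Its measure is the late constant, the first-order constant of substrate loss between the last two readings: the birch run gives 0.00189 h⁻¹. Its time, 528 h, is longer than the 250 h asked of the cedar run, so cedar is still on its way then.

My first round gives cedar a share of 37.7%. Put back into the birch run, that share leaves 0.0100 M of product unexplained at 250 h, no more than the scatter. If this extra grows with substrate, cedar reaches 38.7%, so I expect a share between the two.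

The same round serves the opening. The elm rate over its first 10 h, less the late rate, and scaled down to the birch catalyst, gives a rough extra of 6.02 × 10⁻⁴ M h⁻¹. Birch then opens at 0.00250 M h⁻¹. The extra share, 0.241, is my ord_C. For ord_S I expect a value above 1, since the oak run reads 0.101 M at 110 h and the birch run reads 0.099 M at 50 h: about the same product in 2.20 times the time, on half the substrate, which as a reading gives an exponent of 1.14. With the extra wholly gone, the exponent would be 1.40.

The forecast gave 0.1, 1.05 and 38%, on the ground that “Tripling the catalyst barely changes the rate”.

The flask gives 0.18, 1.2 and 38.2%.

    free catalyst + substrate ⇌ catalyst-substrate complex (0.7236 M⁻¹ h⁻¹, 4.500 h⁻¹)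
    catalyst-substrate complex → product + free catalyst (0.07704 h⁻¹)
    substrate → product (0.001897 h⁻¹)
    free catalyst → spent catalyst (0.1775 h⁻¹)

At the same amount of product, the oak rate stands at 0.44 of the birch rate, which is below the half that its substrate charge alone would suggest. The late constant puts the half-share time at 367 h, and the birch and oak runs reach half their charge at 362 h and 362 h.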